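## Retrosynthetic overview

1. Target ⇐ open the 19,20-δ-lactone and oxidise the C-20 alcohol to the aldehyde (the GA 20-oxidase order); the 7-carboxyl ⇐ oxidative contraction of ring B of an ent-kauran-7-one enol ether (C-8 migrates from C-7 to C-6, C-7 is extruded, as in kaurenoic acid oxidase).
2. ent-Kaurane ⇐ one cationic cascade modelled on ent-kaurene synthase: allylic C–O ionisation (a vinyl epoxide, which also brings the 12-oxygen), attack of the 8-exo-methylene (ring C), capture of the C-8 cation by a pendant olefin (ring D), exocyclic alkene by loss of silyl.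
3. Cascade substrate ⇐ ent-labdane C-12 aldehyde + chiral allyl sulfonium ylide; the aldehyde ⇐ andrographolide (A/B rings = the ent-copalyl stage, C-3 and C-19 oxygens present) after C-3 inversion, C-7 allylic oxidation and amidyl-radical lactonisation onto C-20.
4. Ring order: A/B (chiral pool) → C → D (same flask) → B contracted 6→5.

Notation: atoms carry the gibberellane/ent-kaurane numbers of the target throughout (the exocyclic CH2 of andrographolide is therefore C-14); β = face of H-5, H-9 and the C-15/C-16 bridge, α = face of C-19 and C-20; the target's 12-OH is α, i.e. (12S).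

Assumption: the ylide from the (1S,4S,5S)-isothiocineole salt 16 (S-alkyl group taken as exo) gives the (12S,13S)-trans-epoxide; if the sense of induction is the opposite, the (1R,4R,5R) sulfide from (R)-limonene is used in the same way.

## Route

Step 1
Reactants: 1 andrographolide
Product: 2 aldehyde diol (C-12 CHO; 3α-OH; 19-OH; 8(14)-methylene)
Conditions: KMnO4 (1.3 eq), MgSO4, THF/H2O, −10 °C
Reagents that add atoms: potassium permanganate [K+].[O-][Mn](=O)(=O)=O
Why: Cold buffered permanganate attacks the electron-poor α-alkylidene lactone faster than the isolated 8(14)-methylene, and the glycol is cleaved (permanganate oxidative cleavage), which frees C-12 as the aldehyde and removes C-13 to C-16 without touching a stereocentre.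

Step 2
Reactants: 2 aldehyde diol
Product: 3 dioxolane diol (C-12 as 1,3-dioxolane)
Conditions: HOCH2CH2OH, PPTS, benzene, reflux (Dean–Stark)
Reagents that add atoms: ethylene glycol OCCO
Why: Acid-catalysed acetalisation protects the enolisable aldehyde for steps 3 to 9 while the 1,3-diol and the exocyclic alkene are left alone.

Step 3
Reactants: 3 dioxolane diol
Product: 4 3α-hydroxy 19-oic acid
Conditions: TEMPO (0.2 eq), PhI(OAc)2 (2.4 eq), pH 7 phosphate buffer, MeCN/H2O, 0 °C → rt
Reagents that add atoms: water O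
Why: The TEMPO/PhI(OAc)2 oxidation (Epp–Widlanski) takes the primary neopentyl alcohol through the aldehyde hydrate to the acid and spares the secondary 3-OH, the alkene and the acetal.

Step 4
Reactants: 4 3α-hydroxy 19-oic acid
Product: 6 3α-hydroxy 19-carboxamide, via acyl imidazolide 5 (not isolated)
Conditions: CDI, THF, rt; then NH3 (7 M in MeOH), 40 °C
Reagents that add atoms: 1,1'-carbonyldiimidazole O=C(n1ccnc1)n1ccnc1 (imidazolyl of 5); ammonia N
Why: CDI activation and ammonolysis (the acid reacts far faster with CDI than the hindered secondary alcohol) give the primary amide that later serves as the N-radical precursor.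

Step 5
Reactants: 6 3α-hydroxy 19-carboxamide
Product: 7 3-oxo 19-carboxamide
Conditions: Dess–Martin periodinane, NaHCO3, CH2Cl2, 0 °C → rt
Reagents that add atoms: none
Why: Dess–Martin oxidation of the only alcohol gives the β-keto amide, which cannot epimerise or decarboxylate because C-4 is quaternary and C-19 is an amide.

Step 6
Reactants: 7 3-oxo 19-carboxamide
Product: 9 3β-acetoxy 19-carboxamide, via lithium 3β-alkoxide 8 (not isolated)
Conditions: L-Selectride (1.3 eq), THF, −78 °C; then Ac2O, DMAP, −78 → 0 °C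
Reagents that add atoms: L-Selectride [Li+].CCC(C)[BH-](C(C)CC)C(C)CC (Li of 8); acetic anhydride CC(=O)OC(C)=O
Why: The bulky trialkylborohydride attacks the 4,4-disubstituted 3-ketone along the equatorial trajectory (axial approach meets H-1β and H-5β), which gives the axial 3β-alkoxide and so inverts the C-3 centre of andrographolide, and the alkoxide is acetylated in the same flask.

Step 7
Reactants: 9 3β-acetoxy 19-carboxamide
Product: 10 7β-hydroxy-3β-acetoxy 19-carboxamide
Conditions: SeO2 (0.3 eq), t-BuOOH, CH2Cl2, rt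
Reagents that add atoms: tert-butyl hydroperoxide CC(C)(C)OO
Why: Sharpless SeO2/TBHP allylic oxidation (ene reaction, then [2,3]-shift) hydroxylates the ring CH2 next to the 1,1-disubstituted alkene from the open β face; this centre becomes sp2 in step 8.

Step 8
Reactants: 10 7β-hydroxy-3β-acetoxy 19-carboxamide
Product: 11 exocyclic enone (7-oxo-8(14)-ene) 3β-acetoxy 19-carboxamide
Conditions: Dess–Martin periodinane, NaHCO3, CH2Cl2, rt
Reagents that add atoms: none
Why: Oxidation of the allylic alcohol gives the enone, which makes both the alkene and the C-6 hydrogens electron-poor for the radical step that follows.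

Step 9
Reactants: 11 exocyclic enone 19-carboxamide
Product: 13 enone aldehyde 19,20-lactone, via iminolactone 12 (not isolated)
Conditions: PhI(OAc)2 (1.5 eq), I2 (1 eq), hν (W lamp), ClCH2CH2Cl, rt; then 1 M HCl, THF, rt
Reagents that add atoms: water O
Why: In this Hofmann–Löffler–Freytag-type N-iodoamide photolysis (Barton, Suárez conditions) the amidyl radical on axial C-19 takes a hydrogen from the syn-axial C-20 methyl (1,6-shift; the 1,5-hydrogens at C-2 and C-6 are deactivated towards the electrophilic N-radical by the β-acetoxy and α-carbonyl groups), iodine transfer and O-cyclisation give the iminolactone, and aqueous acid hydrolyses it together with the dioxolane.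

Step 10
Reactants: 14 (1S,4S,5S)-isothiocineole; 15 2-(chloromethyl)allyl-trimethylsilane
Product: 16 S-[2-(trimethylsilylmethyl)allyl]isothiocineolium tetrafluoroborate
Conditions: NaI (0.1 eq), NaBF4, CH2Cl2/H2O, rt
Reagents that add atoms: sodium tetrafluoroborate [Na+].F[B-](F)(F)F
Why: Iodide-catalysed SN2 alkylation of the sulfide on its exposed exo lone pair gives a single sulfonium diastereomer, isolated as the non-nucleophilic BF4 salt.

Step 11
Reactants: 13 enone aldehyde 19,20-lactone; 16 sulfonium tetrafluoroborate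
Product: 18 (12S,13S)-trans-vinyl epoxide allylsilane, via sulfonium ylide 17 (not isolated)
Conditions: 16, LiHMDS, THF, −78 °C, 10 min; then 13, −78 → −20 °C
Reagents that add atoms: none
Why: In this Aggarwal sulfur-ylide epoxidation (Corey–Chaykovsky type) the chiral allylic ylide adds to the aldehyde (much more electrophilic than enone, lactone or acetate) and the anti-betaine closes to the trans-epoxide, so the reagent sets C-12 and C-13.

Step 12
Reactants: 18 (12S,13S)-trans-vinyl epoxide allylsilane
Product: 19 7-(TBS-oxy)-6,8(14)-diene vinyl epoxide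
Conditions: TBSCl (1.5 eq), then KHMDS (1.05 eq) added last, THF, −78 °C
Reagents that add atoms: tert-butyldimethylsilyl chloride CC(C)(C)[Si](C)(C)Cl
Why: Kinetic deprotonation at C-6 (the only acidic α'-hydrogens; the acetate CH3 is about 5 pK units weaker) with in-situ O-silylation gives the 2-silyloxy diene, which makes C-14 nucleophilic again and stores the C-7 oxygen as an enol ether.

Step 13
Reactants: 19 7-(TBS-oxy)-6,8(14)-diene vinyl epoxide
Product: 20 ent-kaura-6,16-diene 7-OTBS enol ether 12α-OTMS ether (3β-OAc; 19,20-olide)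
Conditions: TMSOTf (10 mol %), 2,6-di-tert-butyl-4-methylpyridine (20 mol %), CH2Cl2, −78 → −40 °C
Reagents that add atoms: none
Why: Proposed new method: Me3Si+ opens the vinyl epoxide at the allylic carbon C-13, the diene terminus C-14 attacks anti to the C–O bond (6-endo, ring C; inversion at C-13 and retention at C-12, so O-12 ends α and trans to C-16), the 2-silyloxyallyl cation is captured at C-8 on the β face by the 2-substituted allylsilane, which a β-C-16 can reach only there (SE2', ring D, sets C-8), and loss of Me3Si+ gives the 16-ene, silylates O-12 and regenerates the catalyst; this copies ent-kaurene synthase (allylic C–O ionisation, exo-methylene attack, C-8 cation, olefin capture, exocyclic alkene), and the closest known reactions are Lewis-acid epoxy-olefin cyclisations of vinyl epoxides and allylsilane-terminated (Sakurai) cation–olefin annulations.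

Step 14
Reactants: 20 ent-kaura-6,16-diene 7-OTBS enol ether
Product: 22 12α-hydroxy-GA37 3-acetate 7-methyl ester, via 6β-iodanyl 7-ketone 21 (not isolated)
Conditions: PhI(OH)OTs (1.05 eq), CH2Cl2/MeOH 1:1, −78 °C → rt
Reagents that add atoms: [hydroxy(tosyloxy)iodo]benzene OI(c1ccccc1)OS(=O)(=O)c1ccc(C)cc1 (iodanyl group of 21); methanol CO
Why: Proposed new method: Koser's reagent attacks the silyl enol ether at C-6 from the β face (the α face is covered by the 19,20-lactone bridge), methanol adds to the C-7 carbonyl and the anti-periplanar C-7–C-8 bond migrates to C-6 with loss of PhI (inversion at C-6 gives the 6β-CO2Me with H-6α as in the target; α-face SN2 by solvent is blocked; the TMS ether is methanolysed), which is the oxidative extrusion of C-7 done by kaurenoic acid oxidase, and the closest known reaction is the iodine(III)-mediated Favorskii-type ring contraction of cyclic ketones and enol ethers (Moriarty, Koser).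

Step 15
Reactants: 22 12α-hydroxy-GA37 3-acetate 7-methyl ester
Product: 24 12α-hydroxy-GA36 (target), via open-lactone dipotassium salt 23 (not isolated)
Conditions: KOH, MeOH/H2O 3:1, 70 °C; then NaHCO3/K2CO3 buffer (pH 8.6), Bu4NCl, TEMPO (0.1 eq), NCS (1.1 eq), CH2Cl2, 0 °C; then 1 M HCl to pH 3
Reagents that add atoms: potassium hydroxide [K+].[OH-]
Why: Saponification opens the δ-lactone to the 20-hydroxy-19-carboxylate and also cleaves the 7-methyl ester and 3-acetate, the oxoammonium oxidation under Einhorn's buffered phase-transfer conditions (TEMPO/NCS) is selective for the primary C-20 alcohol over the two secondary alcohols and stops at the aldehyde while the carboxylates stay ionised (no relactonisation), and acidification gives the target with no stereocentre changed.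

## Compound list

1 | andrographolide | C=C1CC[C@@H]2[C@](C)(CO)[C@H](O)CC[C@@]2(C)[C@@H]1C/C=C1/C(=O)OC[C@H]1O | starting material
2 | aldehyde diol: 8(14)-methylene decalin with 3α-OH, 4α-CH2OH, 4β-CH3, 10α-CH3, H-5β, H-9β, C-9 side chain CH2CHO | C=C1CC[C@@H]2[C@](C)(CO)[C@H](O)CC[C@@]2(C)[C@@H]1CC=O | intermediate
3 | dioxolane diol (2 with C-12 as 1,3-dioxolane) | C=C1CC[C@@H]2[C@](C)(CO)[C@H](O)CC[C@@]2(C)[C@@H]1CC1OCCO1 | intermediate
4 | 3α-hydroxy 19-oic acid | C=C1CC[C@@H]2[C@](C)(C(=O)O)[C@H](O)CC[C@@]2(C)[C@@H]1CC1OCCO1 | intermediate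
5 | acyl imidazolide of 4 | C=C1CC[C@@H]2[C@](C)(C(=O)n3ccnc3)[C@H](O)CC[C@@]2(C)[C@@H]1CC1OCCO1 | intermediate (not isolated)
6 | 3α-hydroxy 19-carboxamide | C=C1CC[C@@H]2[C@](C)(C(N)=O)[C@H](O)CC[C@@]2(C)[C@@H]1CC1OCCO1 | intermediate
7 | 3-oxo 19-carboxamide | C=C1CC[C@@H]2[C@](C)(C(N)=O)C(=O)CC[C@@]2(C)[C@@H]1CC1OCCO1 | intermediate
8 | lithium 3β-alkoxide of the 19-carboxamide | C=C1CC[C@@H]2[C@](C)(C(N)=O)[C@@H]([O-])CC[C@@]2(C)[C@@H]1CC1OCCO1.[Li+] | intermediate (not isolated)
9 | 3β-acetoxy 19-carboxamide | C=C1CC[C@@H]2[C@](C)(C(N)=O)[C@@H](OC(C)=O)CC[C@@]2(C)[C@@H]1CC1OCCO1 | intermediate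
10 | 7β-hydroxy-3β-acetoxy 19-carboxamide | C=C1[C@@H](O)C[C@@H]2[C@](C)(C(N)=O)[C@@H](OC(C)=O)CC[C@@]2(C)[C@@H]1CC1OCCO1 | intermediate
11 | exocyclic enone (7-oxo-8(14)-ene) 3β-acetoxy 19-carboxamide | C=C1C(=O)C[C@@H]2[C@](C)(C(N)=O)[C@@H](OC(C)=O)CC[C@@]2(C)[C@@H]1CC1OCCO1 | intermediate
12 | 19,20-iminolactone (dioxolane still on C-12) | C=C1C(=O)C[C@@H]2[C@]3(C)C(=N)OC[C@]2(CC[C@@H]3OC(C)=O)[C@@H]1CC1OCCO1 | intermediate (not isolated)
13 | enone aldehyde 19,20-lactone (3β-OAc; 7-oxo-8(14)-ene; C-12 CHO) | C=C1C(=O)C[C@@H]2[C@]3(C)C(=O)OC[C@]2(CC[C@@H]3OC(C)=O)[C@@H]1CC=O | intermediate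
14 | (1S,4S,5S)-isothiocineole (4,7,7-trimethyl-6-thiabicyclo[3.2.1]octane) | C[C@H]1CC[C@H]2C[C@@H]1SC2(C)C | starting material
15 | 2-(chloromethyl)allyl-trimethylsilane | C=C(CCl)C[Si](C)(C)C | starting material
16 | S-[2-(trimethylsilylmethyl)allyl]isothiocineolium tetrafluoroborate (S-alkyl exo) | C[C@H]1CC[C@H]2C[C@@H]1[S@+](CC(=C)C[Si](C)(C)C)C2(C)C.F[B-](F)(F)F | intermediate
17 | sulfonium ylide from 16 | C[C@H]1CC[C@H]2C[C@@H]1[S@+]([CH-]C(=C)C[Si](C)(C)C)C2(C)C | intermediate (not isolated)
18 | (12S,13S)-trans-12,13-epoxide; C-13 bears C(=CH2)CH2SiMe3; enone and lactone as in 13 | C=C1C(=O)C[C@@H]2[C@]3(C)C(=O)OC[C@]2(CC[C@@H]3OC(C)=O)[C@@H]1C[C@@H]1O[C@H]1C(=C)C[Si](C)(C)C | intermediate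
19 | 7-(TBS-oxy)-6,8(14)-diene of 18 | C=C1C(O[Si](C)(C)C(C)(C)C)=C[C@@H]2[C@]3(C)C(=O)OC[C@]2(CC[C@@H]3OC(C)=O)[C@@H]1C[C@@H]1O[C@H]1C(=C)C[Si](C)(C)C | intermediate
20 | 3β-acetoxy-7-(TBS-oxy)-12α-(TMS-oxy)-ent-kaura-6,16-dien-19,20-olide | C=C1C[C@]23C[C@H]1[C@@H](O[Si](C)(C)C)C[C@H]2[C@@]45CC[C@H](OC(C)=O)[C@@](C)(C(=O)OC4)[C@H]5C=C3O[Si](C)(C)C(C)(C)C | intermediate
21 | 6β-[phenyl(tosyloxy)-λ3-iodanyl] 7-ketone of 20 | C=C1C[C@]23C[C@H]1[C@@H](O[Si](C)(C)C)C[C@H]2[C@@]45CC[C@H](OC(C)=O)[C@@](C)(C(=O)OC4)[C@H]5[C@H](I(c6ccccc6)OS(=O)(=O)c6ccc(C)cc6)C3=O | intermediate (not isolated)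
22 | 12α-hydroxy-GA37 3-acetate 7-methyl ester (ent-gibberell-16-ene; 19,20-lactone; 6β-CO2Me) | C=C1C[C@]23C[C@H]1[C@@H](O)C[C@H]2[C@]14CC[C@H](OC(C)=O)[C@@](C)(C(=O)OC4)[C@H]1[C@@H]3C(=O)OC | intermediate
23 | open-lactone dipotassium salt (3β,12α,20-triol 7,19-dicarboxylate) | C=C1C[C@]23C[C@H]1[C@@H](O)C[C@H]2[C@]1(CO)CC[C@H](O)[C@@](C)(C(=O)[O-])[C@H]1[C@@H]3C(=O)[O-].[K+].[K+] | intermediate (not isolated)
24 | 12α-hydroxy-GA36 (CNP0218328.1) | C=C1C[C@]23C[C@H]1[C@@H](O)C[C@H]2[C@]1(C=O)CC[C@H](O)[C@@](C)(C(=O)O)[C@H]1[C@@H]3C(=O)O | target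

## Totals and risks

Total step count: 15. Longest linear sequence: 14 steps (steps 1–9 and 11–15, from andrographolide); step 10 is a one-step side branch.

The three steps most likely to fail:

Step 13 (cascade). The epoxide may rearrange or eliminate, or ring D may fail to close. The fallback sets out from 18 and comes back at 20. It replaces the cationic cascade by a polarity-reversed Pd–trimethylenemethane [3+2] cycloaddition (Trost). Pd(OAc)2/P(OiPr)3 in THF at 60 °C ionises the vinyl epoxide and the alkoxide takes the Me3Si group from C-17. The substituted terminus C-13 then adds to the enone β-carbon C-14 and the C-8 enolate closes on C-15, which gives the 3β-acetoxy-7-oxo-12α-(TMS-oxy)-ent-kaur-16-en-19,20-olide F6. KHMDS/TBSCl as in step 12 converts it into 20.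

Step 9 (remote C-20 functionalisation). The amidyl radical may take H-2 or H-6 instead. The fallback sets out from 11 and comes back at 13. It replaces radical hydrogen transfer by acyl-nitrene C–H insertion (the ApSimon–Edwards approach to 19,20-bridged diterpenoids). The amide is deamidated with t-BuONO/AcOH to the enone 19-oic acid F1. DPPA/Et3N gives the acyl azide F2. Photolysis (254 nm, CH2Cl2, −40 °C) inserts the nitrene into the syn-axial C-20–H to give the δ-lactam F3. NOBF4/pyridine gives the N-nitrosolactam F4, which on warming loses N2 (White rearrangement) to give the 19,20-lactone dioxolane F5. 1 M HCl/THF then frees the aldehyde to give 13.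

Step 14 (oxidative ring contraction). The iodane may attack the 16-ene, or the hindered C-7 carbonyl may not add methanol. The fallback sets out from 20 and comes back at 24. It uses a two-stage halogenation and base-induced quasi-Favorskii (semibenzilic) rearrangement. NBS in THF at −78 °C gives the 6β-bromo-7-ketone F7. NaOMe/MeOH (0 °C → rt) adds to C-7 and C-8 migrates with loss of bromide; the acetate and TMS ether are cleaved as well, which gives 12α-hydroxy-GA37 7-methyl ester F8. F8 is taken through the conditions of step 15 to 24.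

Further compounds
F1 | step 9 | enone 19-oic acid (11 with CO2H in place of CONH2) | C=C1C(=O)C[C@@H]2[C@](C)(C(=O)O)[C@@H](OC(C)=O)CC[C@@]2(C)[C@@H]1CC1OCCO1
F2 | step 9 | 19-acyl azide | C=C1C(=O)C[C@@H]2[C@](C)(C(=O)N=[N+]=[N-])[C@@H](OC(C)=O)CC[C@@]2(C)[C@@H]1CC1OCCO1
F3 | step 9 | 19,20-δ-lactam | C=C1C(=O)C[C@@H]2[C@]3(C)C(=O)NC[C@]2(CC[C@@H]3OC(C)=O)[C@@H]1CC1OCCO1
F4 | step 9 | N-nitroso 19,20-δ-lactam | C=C1C(=O)C[C@@H]2[C@]3(C)C(=O)N(N=O)C[C@]2(CC[C@@H]3OC(C)=O)[C@@H]1CC1OCCO1
F5 | step 9 | 19,20-lactone dioxolane (13 with C-12 as 1,3-dioxolane) | C=C1C(=O)C[C@@H]2[C@]3(C)C(=O)OC[C@]2(CC[C@@H]3OC(C)=O)[C@@H]1CC1OCCO1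
F6 | step 13 | 3β-acetoxy-7-oxo-12α-(TMS-oxy)-ent-kaur-16-en-19,20-olide | C=C1C[C@]23C[C@H]1[C@@H](O[Si](C)(C)C)C[C@H]2[C@@]45CC[C@H](OC(C)=O)[C@@](C)(C(=O)OC4)[C@H]5CC3=O
F7 | step 14 | 6β-bromo-7-ketone (F6 with 6β-Br) | C=C1C[C@]23C[C@H]1[C@@H](O[Si](C)(C)C)C[C@H]2[C@@]45CC[C@H](OC(C)=O)[C@@](C)(C(=O)OC4)[C@H]5[C@H](Br)C3=O
F8 | step 14 | 12α-hydroxy-GA37 7-methyl ester | C=C1C[C@]23C[C@H]1[C@@H](O)C[C@H]2[C@]14CC[C@H](O)[C@@](C)(C(=O)OC4)[C@H]1[C@@H]3C(=O)OC
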